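## Retrosynthetic overview

1. The pyranone C ring is formed last, by a one-pot Claisen–Schmidt / Algar–Flynn–Oyamada sequence from a ring-A o-hydroxyacetophenone carrying the lavandulyl group and MOM-protected 2,4-dihydroxybenzaldehyde (ring B, bought); global MOM removal then gives the target.
2. The acetophenone comes from ortho-acetylation of a lavandulyl phenol.
3. The lavandulyl phenol comes from DIBAL / isopropylidene-Wittig opening of a temporary seven-membered aryl lactone (a 4-isopropenyl-1-benzoxepin-2-one).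
4. Key disconnection: the ArCH2–CH bond of that lactone, made from the NHC-bound homoenolate of 4-methylpenta-2,4-dienal (β-carbon made nucleophilic) and a ring-A o-quinone methide (formal [4+3]). Both carbons are natively electrophilic, and this step sets the only stereocentre.
5. Ring order: ring A is bought as symmetrical 2,6-dihydroxy-4-methoxybenzaldehyde (so there is no C6/C8 regiochemistry problem), then the transient benzoxepinone is formed and opened, then ring C is closed.

Assumption 1: 2,6-dihydroxy-4-methoxybenzaldehyde is taken as a catalogue starting material.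
Assumption 2: whichever antipode of the aminoindanol-derived N-mesityl triazolium catalyst delivers Si-face attack at the enal β-carbon, i.e. the (4S)-lactone, is taken; both antipodes are commercial, and the first run shows the sense of induction.

## Route

Step 1
Reactants: 1 methacrolein (2-methylprop-2-enal)
Product: 2 (2E)-4-methylpenta-2,4-dienal
Conditions: Ph3P=CHCHO (1.0 equiv), 1 (3 equiv), CHCl3, 60 °C (sealed), 24 h; distil
Reagents that add atoms: (triphenylphosphoranylidene)acetaldehyde, O=CC=P(c1ccccc1)(c1ccccc1)c1ccccc1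
Why: Wittig olefination with a stabilised ylide gives the (E)-enal, and the excess of the volatile, more electrophilic methacrolein suppresses a second homologation.

Step 2
Reactants: 3 2,6-dihydroxy-4-methoxybenzaldehyde
Product: 4 2-hydroxy-4-methoxy-6-(methoxymethoxy)benzaldehyde
Conditions: MOMCl (1.05 equiv), K2CO3 (1.1 equiv), acetone, 0 °C → rt
Reagents that add atoms: chloromethyl methyl ether, COCCl
Why: Williamson O-alkylation of a symmetrical diol stops at the mono-ether because the remaining OH is locked in a hydrogen bond to the aldehyde; the MOM group keeps the later o-quinone methide neutral and becomes the 7-O protecting group.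

Step 3
Reactants: 4 2-hydroxy-4-methoxy-6-(methoxymethoxy)benzaldehyde
Product: 6 5-methoxy-3-(methoxymethoxy)-2-[(4-methylbenzenesulfonyl)methyl]phenol, via benzyl alcohol 5 (not isolated)
Conditions: NaBH4 (0.6 equiv), MeOH, 0 °C, 30 min; then TolSO2Na (3 equiv), aq NaHSO4 to pH 3, 0 °C → rt, 1 h
Reagents that add atoms: sodium 4-methylbenzenesulfinate, Cc1ccc(cc1)S(=O)[O-].[Na+]
Why: Borohydride reduction gives a very easily ionised 2-hydroxybenzyl alcohol whose benzylic cation is captured at sulfur by excess sulfinate (SN1-type sulfonylation), giving a bench-stable, base-triggered o-quinone methide precursor.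

Step 4
Reactants: 6 5-methoxy-3-(methoxymethoxy)-2-[(4-methylbenzenesulfonyl)methyl]phenol, 2 (2E)-4-methylpenta-2,4-dienal
Product: 8 (4S)-8-methoxy-6-(methoxymethoxy)-4-(prop-1-en-2-yl)-4,5-dihydro-1-benzoxepin-2(3H)-one, via o-quinone methide 7 (not isolated)
Conditions: 2 (2 equiv), N-mesityl cis-aminoindanol-derived triazolium BF4 (15 mol %, the enantiomer that gives the (4S)-lactone), Cs2CO3 (1.5 equiv), 4 Å MS, THF, 0 °C → rt
Reagents that add atoms: none
Why: Base releases o-quinone methide 7 from sulfone 6 while the chiral triazolylidene turns enal 2 into its homoenolate (Breslow intermediate, nucleophilic C-3), which adds to the exocyclic CH2 of 7 before the phenoxide closes the acyl azolium to the seven-membered lactone (NHC-catalysed homoenolate / o-quinone methide formal [4+3] annulation); the stereocentre is set by the catalyst, whose indane wall has to leave the Si face of C-3 open, giving (4S), with β- rather than δ-attack expected as for other 2,4-dienals.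

Step 5
Reactants: 8 (4S)-8-methoxy-6-(methoxymethoxy)-4-(prop-1-en-2-yl)-4,5-dihydro-1-benzoxepin-2(3H)-one
Product: 10 5-methoxy-3-(methoxymethoxy)-2-[(2R)-5-methyl-2-(prop-1-en-2-yl)hex-4-en-1-yl]phenol, via aluminium lactolate 9 (not isolated)
Conditions: DIBAL-H (1.15 equiv), CH2Cl2, −78 °C, 1 h; then Ph3P=CMe2 (3.5 equiv; from i-PrPPh3I, n-BuLi, THF, 0 °C), −78 °C → rt; Rochelle salt
Reagents that add atoms: isopropyltriphenylphosphonium iodide, CC(C)[P+](c1ccccc1)(c1ccccc1)c1ccccc1.[I-]
Why: Half-reduction of the aryl lactone gives the aluminium lactolate, which opens to the aldehyde on warming and is trapped by the non-stabilised isopropylidene ylide (one-pot DIBAL reduction / Wittig olefination), completing the prenyl arm and freeing the phenol; the stereocentre is β to the carbonyl and is not touched (the descriptor changes from S to R only because the CIP priorities change).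

Step 6
Reactants: 10 5-methoxy-3-(methoxymethoxy)-2-[(2R)-5-methyl-2-(prop-1-en-2-yl)hex-4-en-1-yl]phenol
Product: 12 1-{2-hydroxy-6-methoxy-4-(methoxymethoxy)-3-[(2R)-5-methyl-2-(prop-1-en-2-yl)hex-4-en-1-yl]phenyl}ethan-1-one, via bromomagnesium phenolate 11 (not isolated)
Conditions: EtMgBr (1.05 equiv), Et2O–toluene, 0 °C; AcCl (1.1 equiv), toluene, 0 °C → rt; aq NH4Cl
Reagents that add atoms: acetyl chloride, CC(=O)Cl
Why: Metal-template (ortho-coordinated) Friedel–Crafts acylation, in which the magnesium phenolate delivers the acyl chloride through a six-membered chelate to the only free ortho carbon, so no protic or strong Lewis acid meets the acid-sensitive lavandulyl alkenes.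

Step 7
Reactants: 13 2,4-dihydroxybenzaldehyde
Product: 14 2,4-bis(methoxymethoxy)benzaldehyde
Conditions: MOMCl (2.6 equiv), K2CO3 (4 equiv), acetone, reflux
Reagents that add atoms: chloromethyl methyl ether, COCCl
Why: Williamson O-alkylation of both phenols gives a base-stable, non-phenolic (hence electrophilic) aldehyde for the condensation.

Step 8
Reactants: 12 1-{2-hydroxy-6-methoxy-4-(methoxymethoxy)-3-[(2R)-5-methyl-2-(prop-1-en-2-yl)hex-4-en-1-yl]phenyl}ethan-1-one, 14 2,4-bis(methoxymethoxy)benzaldehyde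
Product: 16 2-[2,4-bis(methoxymethoxy)phenyl]-3-hydroxy-5-methoxy-7-(methoxymethoxy)-8-[(2R)-5-methyl-2-(prop-1-en-2-yl)hex-4-en-1-yl]-4H-chromen-4-one, via chalcone 15 (not isolated)
Conditions: KOH (50% aq, 10 equiv), EtOH, rt, 36 h; then 30% H2O2 (6 equiv), 0 °C → rt, 3 h; AcOH to pH 6
Reagents that add atoms: hydrogen peroxide, OO
Why: Claisen–Schmidt condensation gives the 2'-hydroxychalcone, which alkaline peroxide converts in the same pot into the flavonol (Algar–Flynn–Oyamada epoxidation / 6-endo cyclisation / oxidation); isolated alkenes are inert to nucleophilic peroxide and the remote stereocentre is untouched.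

Step 9
Reactants: 16 2-[2,4-bis(methoxymethoxy)phenyl]-3-hydroxy-5-methoxy-7-(methoxymethoxy)-8-[(2R)-5-methyl-2-(prop-1-en-2-yl)hex-4-en-1-yl]-4H-chromen-4-one
Product: 17 methylkushenol C, 2-(2,4-dihydroxyphenyl)-3,7-dihydroxy-5-methoxy-8-[(2R)-5-methyl-2-(prop-1-en-2-yl)hex-4-en-1-yl]-4H-chromen-4-one
Conditions: 3 M aq HCl–MeOH (1:6), 40 °C, 2–3 h (stop at full conversion)
Reagents that add atoms: none
Why: Acid-catalysed transacetalisation to dimethoxymethane removes all three MOM ethers, while the 5-OMe and, at 40 °C or below, the lavandulyl alkenes survive (standard end-game for prenylated flavonoids).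

## Compound list

1 | methacrolein | C=C(C)C=O | starting material
2 | (2E)-4-methylpenta-2,4-dienal | C=C(C)/C=C/C=O | intermediate
3 | 2,6-dihydroxy-4-methoxybenzaldehyde | COc1cc(O)c(C=O)c(O)c1 | starting material
4 | 2-hydroxy-4-methoxy-6-(methoxymethoxy)benzaldehyde | COCOc1cc(OC)cc(O)c1C=O | intermediate
5 | 2-(hydroxymethyl)-5-methoxy-3-(methoxymethoxy)phenol | COCOc1cc(OC)cc(O)c1CO | intermediate (not isolated)
6 | 5-methoxy-3-(methoxymethoxy)-2-[(4-methylbenzenesulfonyl)methyl]phenol | COCOc1cc(OC)cc(O)c1CS(=O)(=O)c1ccc(C)cc1 | intermediate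
7 | 3-methoxy-5-(methoxymethoxy)-6-methylidenecyclohexa-2,4-dien-1-one | C=C1C(=O)C=C(OC)C=C1OCOC | intermediate (not isolated)
8 | (4S)-8-methoxy-6-(methoxymethoxy)-4-(prop-1-en-2-yl)-4,5-dihydro-1-benzoxepin-2(3H)-one | C=C(C)[C@@H]1CC(=O)Oc2cc(OC)cc(OCOC)c2C1 | intermediate
9 | diisobutylaluminium (4S)-8-methoxy-6-(methoxymethoxy)-4-(prop-1-en-2-yl)-2,3,4,5-tetrahydro-1-benzoxepin-2-olate (C2 epimers) | C=C(C)[C@@H]1CC(O[Al](CC(C)C)CC(C)C)Oc2cc(OC)cc(OCOC)c2C1 | intermediate (not isolated)
10 | 5-methoxy-3-(methoxymethoxy)-2-[(2R)-5-methyl-2-(prop-1-en-2-yl)hex-4-en-1-yl]phenol | C=C(C)[C@H](CC=C(C)C)Cc1c(O)cc(OC)cc1OCOC | intermediate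
11 | bromomagnesium 5-methoxy-3-(methoxymethoxy)-2-[(2R)-5-methyl-2-(prop-1-en-2-yl)hex-4-en-1-yl]phenolate | C=C(C)[C@H](CC=C(C)C)Cc1c([O-])cc(OC)cc1OCOC.[Mg+2].[Br-] | intermediate (not isolated)
12 | 1-{2-hydroxy-6-methoxy-4-(methoxymethoxy)-3-[(2R)-5-methyl-2-(prop-1-en-2-yl)hex-4-en-1-yl]phenyl}ethan-1-one | C=C(C)[C@H](CC=C(C)C)Cc1c(OCOC)cc(OC)c(C(C)=O)c1O | intermediate
13 | 2,4-dihydroxybenzaldehyde | O=Cc1ccc(O)cc1O | starting material
14 | 2,4-bis(methoxymethoxy)benzaldehyde | COCOc1ccc(C=O)c(OCOC)c1 | intermediate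
15 | (2E)-3-[2,4-bis(methoxymethoxy)phenyl]-1-{2-hydroxy-6-methoxy-4-(methoxymethoxy)-3-[(2R)-5-methyl-2-(prop-1-en-2-yl)hex-4-en-1-yl]phenyl}prop-2-en-1-one | C=C(C)[C@H](CC=C(C)C)Cc1c(OCOC)cc(OC)c(C(=O)/C=C/c2ccc(OCOC)cc2OCOC)c1O | intermediate (not isolated)
16 | 2-[2,4-bis(methoxymethoxy)phenyl]-3-hydroxy-5-methoxy-7-(methoxymethoxy)-8-[(2R)-5-methyl-2-(prop-1-en-2-yl)hex-4-en-1-yl]-4H-chromen-4-one | C=C(C)[C@H](CC=C(C)C)Cc1c(OCOC)cc(OC)c2c(=O)c(O)c(-c3ccc(OCOC)cc3OCOC)oc12 | intermediate
17 | methylkushenol C | C=C(C)[C@H](CC=C(C)C)Cc1c(O)cc(OC)c2c(=O)c(O)c(-c3ccc(O)cc3O)oc12 | target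

## Step count and weak points

Total step count: 9.
Longest linear sequence: 7 steps (steps 2, 3, 4, 5, 6, 8, 9; from 3 to 17).

Three steps most likely to fail:

Step 4 (key annulation). The electron-rich o-quinone methide may oligomerise or alkylate the carbene, the dienyl homoenolate may be protonated or react at the δ-carbon, and the enantioselectivity on this substrate pair is untested. The fallback keeps the homoenolate but changes the electrophile from the quinone methide to the aldehyde carbonyl. It sets out from 4: the carbene-catalysed homoenolate of 2 (same triazolium salt, as the enantiomer that furnishes the (4S) product here) is added to the formyl group of 4 to give the γ-butyrolactone (4S)-5-[2-hydroxy-4-methoxy-6-(methoxymethoxy)phenyl]-4-(prop-1-en-2-yl)oxolan-2-one F1 (C5 epimers are irrelevant). NaBH4 in aqueous NaOH then lets the ortho-phenoxide expel the benzylic carboxylate and reduces the transient quinone methide in situ to (3S)-3-{[2-hydroxy-4-methoxy-6-(methoxymethoxy)phenyl]methyl}-4-methylpent-4-enoic acid F2. High-dilution EDC/DMAP lactonisation onto the phenol gives 8, where the route is rejoined (steps 3 and 4 are replaced).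

Step 6 (ortho-acetylation). O-acylation or para C-acylation may compete, and magnesium halide may loosen the MOM ether. The fallback replaces direct acylation by formylation and one-carbon extension. It sets out from 10: magnesium-mediated ortho-formylation (MgCl2, Et3N, paraformaldehyde, MeCN, reflux; Casnati–Skattebøl) gives 2-hydroxy-6-methoxy-4-(methoxymethoxy)-3-[(2R)-5-methyl-2-(prop-1-en-2-yl)hex-4-en-1-yl]benzaldehyde F3. Excess MeMgBr gives 2-(1-hydroxyethyl)-3-methoxy-5-(methoxymethoxy)-6-[(2R)-5-methyl-2-(prop-1-en-2-yl)hex-4-en-1-yl]phenol F4, and MnO2 oxidation of the benzylic alcohol gives 12, where the route is rejoined.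

Step 8 (condensation / Algar–Flynn–Oyamada). 6'-Methoxy-2'-hydroxychalcones tend to give aurones under these conditions, and the hindered condensation may be slow. The fallback reaches the flavonol through the flavone instead of the chalcone epoxide. It sets out from 12: the KOH condensation with 14 is run alone and chalcone 15 is isolated. Oxidative cyclisation (catalytic I2, DMSO, 110 °C) gives 2-[2,4-bis(methoxymethoxy)phenyl]-5-methoxy-7-(methoxymethoxy)-8-[(2R)-5-methyl-2-(prop-1-en-2-yl)hex-4-en-1-yl]-4H-chromen-4-one F5. C3-lithiation (LDA, THF, −78 °C), borylation with B(OMe)3 and oxidation with H2O2 give 16, where the route is rejoined.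

Further compounds
F1 | step 4 | (4S)-5-[2-hydroxy-4-methoxy-6-(methoxymethoxy)phenyl]-4-(prop-1-en-2-yl)oxolan-2-one (C5 epimers) | C=C(C)[C@@H]1CC(=O)OC1c1c(O)cc(OC)cc1OCOC
F2 | step 4 | (3S)-3-{[2-hydroxy-4-methoxy-6-(methoxymethoxy)phenyl]methyl}-4-methylpent-4-enoic acid | C=C(C)[C@@H](Cc1c(O)cc(OC)cc1OCOC)CC(=O)O
F3 | step 6 | 2-hydroxy-6-methoxy-4-(methoxymethoxy)-3-[(2R)-5-methyl-2-(prop-1-en-2-yl)hex-4-en-1-yl]benzaldehyde | C=C(C)[C@H](CC=C(C)C)Cc1c(OCOC)cc(OC)c(C=O)c1O
F4 | step 6 | 2-(1-hydroxyethyl)-3-methoxy-5-(methoxymethoxy)-6-[(2R)-5-methyl-2-(prop-1-en-2-yl)hex-4-en-1-yl]phenol (carbinol epimers) | C=C(C)[C@H](CC=C(C)C)Cc1c(OCOC)cc(OC)c(C(C)O)c1O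
F5 | step 8 | 2-[2,4-bis(methoxymethoxy)phenyl]-5-methoxy-7-(methoxymethoxy)-8-[(2R)-5-methyl-2-(prop-1-en-2-yl)hex-4-en-1-yl]-4H-chromen-4-one | C=C(C)[C@H](CC=C(C)C)Cc1c(OCOC)cc(OC)c2c(=O)cc(-c3ccc(OCOC)cc3OCOC)oc12
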